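**Assumption (one line):** "(6Z)" refers to the CH2OH‑bearing trisubstituted alkene. In the SMILES its chain carbons are trans, so CIP gives Z. The C‑5 butenolide centre derived from the SMILES is (R).

## Retrosynthetic overview
- The butenolide forms last, by ring‑closing metathesis of the acrylate of a 2‑(PMBO‑CH2)allylic alcohol (23). The (R) carbinol comes from D‑aspartate.
- The Z‑CH2OR trisubstituted alkene and the C6–C7 bond form together in a Johnson–Claisen [3,3] rearrangement of the 2‑substituted allylic alcohol 11. The aldehyde for 11 is made by diazoketone homologation of the aspartate‑derived acid.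
- The E‑trisubstituted alkene comes from a stabilised‑ylide Wittig reaction on the Claisen‑derived aldehyde 14. The 2,6,6‑trimethylcyclohexene ring is bought as β‑cyclocitral and attached by a Cu‑catalysed allyl–allyl coupling.

## Route

**Step 1**
Reactants: 1 (H‑D‑Asp(OMe)‑OH, (R)‑2‑amino‑4‑methoxy‑4‑oxobutanoic acid)
Product: 2 ((R)‑2‑hydroxy‑4‑methoxy‑4‑oxobutanoic acid)
Conditions: NaNO2, 1 M H2SO4 (aq), 0 °C → rt
Reagents that add atoms: water, O
Why: Diazotisation of an α‑amino acid proceeds with retention through an α‑lactone, so the bought (R) centre is carried over unchanged.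

**Step 2**
Reactants: 2
Product: 3 ((R)‑2‑(TBSO)‑4‑methoxy‑4‑oxobutanoic acid)
Conditions: TBSCl, imidazole, DMF, rt; then THF/H2O/AcOH
Reagents that add atoms: TBSCl, CC(C)(C)[Si](C)(C)Cl
Why: The OH is silylated, and the silyl ester formed at the same time is hydrolysed on mild acidic work‑up, leaving the free acid and methyl ester.

**Step 3**
Reactants: 3, 4 (diazomethane)
Product: 5 (methyl (R)‑3‑(TBSO)‑5‑diazo‑4‑oxopentanoate)
Conditions: (COCl)2, cat. DMF, CH2Cl2, 0 °C; then CH2N2 (2.5 equiv), Et2O, 0 °C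
Reagents that add atoms: none
Why: The acid chloride is converted to the diazoketone (Arndt–Eistert first stage) in the presence of the methyl ester; the stereocentre is not involved.

**Step 4**
Reactants: 5
Product: 6 (methyl (R)‑3‑(TBSO)‑5‑(PMBO)‑4‑oxopentanoate)
Conditions: PMBOH (3 equiv), Rh2(OAc)4 (1 mol %), CH2Cl2, rt
Reagents that add atoms: 4‑methoxybenzyl alcohol, COc1ccc(CO)cc1
Why: The Rh‑carbenoid undergoes O–H insertion into the alcohol (Rh‑catalysed), installing the protected CH2OH on the ketone.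

**Step 5**
Reactants: 6
Product: 7 (methyl (R)‑3‑(TBSO)‑4‑{[(4‑methoxybenzyl)oxy]methyl}pent‑4‑enoate)
Conditions: Zn, CH2Br2, TiCl4, THF/CH2Cl2, 0 °C → rt
Reagents that add atoms: dibromomethane, C(Br)Br
Why: Takai–Lombardo methylenation converts the ketone to the 1,1‑disubstituted alkene without basic conditions, avoiding E1cB loss of the β‑silyloxy group and epimerisation, and it leaves the ester untouched.

**Step 6**
Reactants: 7
Product: 8 ((R)‑3‑(TBSO)‑4‑(PMBOCH2)pent‑4‑enal)
Conditions: DIBAL‑H (1.05 equiv), CH2Cl2, −78 °C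
Reagents that add atoms: none
Why: Low‑temperature DIBAL stops at the aldehyde stage; the alkene and the silyl and PMB ethers are inert.

**Step 7**
Reactants: 9 (2‑bromoprop‑2‑en‑1‑ol)
Product: 10 (1‑[(2‑bromoallyloxy)methyl]‑4‑methoxybenzene)
Conditions: NaH, PMBCl, cat. TBAI, THF/DMF, 0 °C
Reagents that add atoms: 4‑methoxybenzyl chloride, COc1ccc(CCl)cc1
Why: Williamson etherification prepares the vinyl‑bromide partner that carries the future a8‑CH2OH as a PMB ether.

**Step 8**
Reactants: 8, 10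
Product: 11 ((5R)‑5‑(TBSO)‑2,6‑bis{[(4‑methoxybenzyl)oxy]methyl}hepta‑1,6‑dien‑3‑ol, C3 epimeric mixture)
Conditions: CrCl2, cat. NiCl2, DMF, rt
Reagents that add atoms: none
Why: Nozaki–Hiyama–Kishi vinylation adds chemoselectively to the aldehyde; the new carbinol is destroyed in the next step, so its configuration does not matter.

**Step 9 (key step)**
Reactants: 11, 12 (triethyl orthoacetate)
Product: 13 (ethyl (4Z,7R)‑7‑(TBSO)‑4,8‑bis(PMBO‑methyl)nona‑4,8‑dienoate)
Conditions: 12 (10 equiv), cat. EtCO2H, 140 °C, sealed tube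
Reagents that add atoms: none
Why: Johnson–Claisen ([3,3]‑sigmatropic) rearrangement through a chair transition state with the C3 substituent equatorial, as in Johnson's 2‑methylallyl‑carbinol polyene work. This forms the C6–C7 bond and the trisubstituted alkene with CH2OPMB cis to the CH2–C5 chain (Z by CIP, as in the target).

**Step 10**
Reactants: 13
Product: 14 ((4Z,7R)‑7‑(TBSO)‑4,8‑bis(PMBO‑methyl)nona‑4,8‑dienal)
Conditions: DIBAL‑H (1.1 equiv), CH2Cl2, −78 °C
Reagents that add atoms: none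
Why: Controlled DIBAL reduction of the ester to the aldehyde.

**Step 11**
Reactants: 14, 15 (ethyl 2‑(triphenylphosphoranylidene)propanoate)
Product: 16 (ethyl (2E,6Z,9R)‑9‑(TBSO)‑2‑methyl‑6,10‑bis(PMBO‑methyl)undeca‑2,6,10‑trienoate)
Conditions: toluene, 80 °C
Reagents that add atoms: none
Why: A stabilised‑ylide Wittig reaction gives the E‑α‑methyl enoate with high selectivity, setting the chain‑trans trisubstituted alkene.

**Step 12**
Reactants: 16
Product: 17 ((2E,6Z,9R)‑9‑(TBSO)‑6,10‑bis(PMBO‑methyl)‑2‑methylundeca‑2,6,10‑trien‑1‑ol)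
Conditions: DIBAL‑H (2.5 equiv), CH2Cl2, −78 → 0 °C
Reagents that add atoms: none
Why: The enoate is reduced to the allylic alcohol without touching the alkenes or the ethers.

**Step 13**
Reactants: 17
Product: 18 (the (2E,6Z,9R) allylic bromide, 17 with Br in place of OH)
Conditions: CBr4, PPh3, CH2Cl2, 0 °C
Reagents that add atoms: carbon tetrabromide, BrC(Br)(Br)Br
Why: Appel bromination under neutral conditions leaves the PMB and silyl ethers intact.

**Step 14**
Reactants: 19 (β‑cyclocitral)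
Product: 20 ((2,6,6‑trimethylcyclohex‑1‑enyl)methanol)
Conditions: NaBH4, MeOH, 0 °C
Reagents that add atoms: none
Why: Simple carbonyl reduction.

**Step 15**
Reactants: 20
Product: 21 (1‑(chloromethyl)‑2,6,6‑trimethylcyclohexene)
Conditions: MsCl, 2,6‑lutidine, LiCl, DMF, 0 °C
Reagents that add atoms: lithium chloride, [Li+].[Cl-]
Why: The allylic mesylate is displaced in situ by chloride (Collington–Meyers), giving the ring electrophile without isomerisation.

**Step 16**
Reactants: 18, 21
Product: 22 (TBS ether carrying the ring, the two PMB ethers and the 1,1‑disubstituted alkene)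
Conditions: (i) 21, Mg, THF; (ii) 18, cat. Li2CuCl4, THF, −30 → 0 °C
Reagents that add atoms: none
Why: Cu‑catalysed SN2 coupling of the ring‑CH2MgCl (from 21) with the allylic bromide joins the two CH2 groups and keeps the E alkene.

**Step 17**
Reactants: 22
Product: 23 (free secondary allylic alcohol)
Conditions: HF·pyridine, THF/pyridine, 0 °C → rt
Reagents that add atoms: none
Why: The buffered fluoride removes the secondary TBS ether and leaves PMB ethers and alkenes intact, without touching C5.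

**Step 18**
Reactants: 23, 24 (acryloyl chloride)
Product: 25 (acrylate ester)
Conditions: Et3N, cat. DMAP, CH2Cl2, 0 °C
Reagents that add atoms: none
Why: Esterification at O5 with retention supplies the RCM partner.

**Step 19**
Reactants: 25
Product: 26 ((R)‑butenolide bearing two PMB ethers)
Conditions: Grubbs II (10 mol %), CH2Cl2 (3 mM), 40 °C
Reagents that add atoms: none
Why: Ring‑closing metathesis of the acrylate with the 1,1‑disubstituted alkene forms the 4‑(PMBOCH2)‑butenolide and releases ethylene. The stereocentre is untouched.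

**Step 20**
Reactants: 26
Product: 27 ((6Z)‑neomanoalide)
Conditions: DDQ (2.6 equiv), CH2Cl2/pH 7 buffer 18:1, 0 °C
Reagents that add atoms: none
Why: Oxidative removal of both PMB ethers under neutral conditions gives the two free CH2OH groups.

## Compound list
1 | H‑D‑Asp(OMe)‑OH | N[C@H](CC(=O)OC)C(=O)O | starting material
2 | (R)‑2‑hydroxy‑4‑methoxy‑4‑oxobutanoic acid | O[C@H](CC(=O)OC)C(=O)O | intermediate
3 | (R)‑2‑(TBSO)‑4‑methoxy‑4‑oxobutanoic acid | CC(C)(C)[Si](C)(C)O[C@H](CC(=O)OC)C(=O)O | intermediate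
4 | diazomethane | C=[N+]=[N-] | starting material
5 | methyl (R)‑3‑(TBSO)‑5‑diazo‑4‑oxopentanoate | CC(C)(C)[Si](C)(C)O[C@H](CC(=O)OC)C(=O)C=[N+]=[N-] | intermediate
6 | methyl (R)‑3‑(TBSO)‑5‑(PMBO)‑4‑oxopentanoate | CC(C)(C)[Si](C)(C)O[C@H](CC(=O)OC)C(=O)COCc1ccc(OC)cc1 | intermediate
7 | methyl (R)‑3‑(TBSO)‑4‑(PMBOCH2)pent‑4‑enoate | CC(C)(C)[Si](C)(C)O[C@H](CC(=O)OC)C(=C)COCc1ccc(OC)cc1 | intermediate
8 | (R)‑3‑(TBSO)‑4‑(PMBOCH2)pent‑4‑enal | CC(C)(C)[Si](C)(C)O[C@H](CC=O)C(=C)COCc1ccc(OC)cc1 | intermediate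
9 | 2‑bromoprop‑2‑en‑1‑ol | C=C(Br)CO | starting material
10 | 2‑bromoallyl PMB ether | C=C(Br)COCc1ccc(OC)cc1 | intermediate
11 | bis(PMBO‑methyl) allylic alcohol (C3 epimers) | CC(C)(C)[Si](C)(C)O[C@H](CC(O)C(=C)COCc1ccc(OC)cc1)C(=C)COCc1ccc(OC)cc1 | intermediate
12 | triethyl orthoacetate | CCOC(C)(OCC)OCC | starting material
13 | ethyl (4Z,7R)‑7‑(TBSO)‑4,8‑bis(PMBOCH2)nona‑4,8‑dienoate | CCOC(=O)CC/C(COCc1ccc(OC)cc1)=C/C[C@@H](O[Si](C)(C)C(C)(C)C)C(=C)COCc1ccc(OC)cc1 | intermediate
14 | aldehyde from 13 | O=CCC/C(COCc1ccc(OC)cc1)=C/C[C@@H](O[Si](C)(C)C(C)(C)C)C(=C)COCc1ccc(OC)cc1 | intermediate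
15 | ethyl 2‑(triphenylphosphoranylidene)propanoate | CCOC(=O)C(C)=P(c1ccccc1)(c1ccccc1)c1ccccc1 | starting material
16 | E‑enoate | CCOC(=O)/C(C)=C/CC/C(COCc1ccc(OC)cc1)=C/C[C@@H](O[Si](C)(C)C(C)(C)C)C(=C)COCc1ccc(OC)cc1 | intermediate
17 | allylic alcohol | OC/C(C)=C/CC/C(COCc1ccc(OC)cc1)=C/C[C@@H](O[Si](C)(C)C(C)(C)C)C(=C)COCc1ccc(OC)cc1 | intermediate
18 | allylic bromide | BrC/C(C)=C/CC/C(COCc1ccc(OC)cc1)=C/C[C@@H](O[Si](C)(C)C(C)(C)C)C(=C)COCc1ccc(OC)cc1 | intermediate
19 | β‑cyclocitral | CC1=C(C=O)C(C)(C)CCC1 | starting material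
20 | β‑cyclogeraniol | CC1=C(CO)C(C)(C)CCC1 | intermediate
21 | β‑cyclogeranyl chloride | CC1=C(CCl)C(C)(C)CCC1 | intermediate
22 | coupled TBS ether | CC1=C(CC/C(C)=C/CC/C(COCc2ccc(OC)cc2)=C/C[C@@H](O[Si](C)(C)C(C)(C)C)C(=C)COCc2ccc(OC)cc2)C(C)(C)CCC1 | intermediate
23 | free allylic alcohol | CC1=C(CC/C(C)=C/CC/C(COCc2ccc(OC)cc2)=C/C[C@@H](O)C(=C)COCc2ccc(OC)cc2)C(C)(C)CCC1 | intermediate
24 | acryloyl chloride | C=CC(=O)Cl | starting material
25 | acrylate ester | CC1=C(CC/C(C)=C/CC/C(COCc2ccc(OC)cc2)=C/C[C@@H](OC(=O)C=C)C(=C)COCc2ccc(OC)cc2)C(C)(C)CCC1 | intermediate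
26 | bis‑PMB butenolide | CC1=C(CC/C(C)=C/CC/C(COCc2ccc(OC)cc2)=C/C[C@H]2OC(=O)C=C2COCc2ccc(OC)cc2)C(C)(C)CCC1 | intermediate
27 | (6Z)‑neomanoalide | CC1=C(CC/C(C)=C/CC/C(=C/C[C@H]2OC(=O)C=C2CO)CO)C(C)(C)CCC1 | target

## Totals
- Total steps: 20.
- Longest linear sequence: 17 (1→2→3→5→6→7→8→11→13→14→16→17→18→22→23→25→26→27 in compound numbers, i.e. Steps 1–6, 8–13, 16–20).

## Three steps most likely to fail
1. **Step 19 (RCM).** Acrylate closure onto a 1,1‑disubstituted alkene is slow, and the Z‑trisubstituted alkene could give a δ‑lactone instead.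
   Fallback (different approach): carry the C4/C3 unit as an α‑silyloxy TMS‑alkyne (made from acid 3 via the aldehyde and an Ohira–Bestmann/Corey–Fuchs alkyne synthesis). After the chain is built, remove TBS/TMS, form the γ‑hydroxy ynoate (2 BuLi, ClCO2Me), and close the butenolide by cuprate conjugate addition of a PMBOCH2 nucleophile with lactonisation.
2. **Step 16 (allyl–allyl Cu coupling with the hindered β‑cyclogeranyl Grignard).** It may give γ‑coupling or homocoupling.
   Fallback: replace Steps 11–16 by a Julia–Kocienski olefination of aldehyde 14 with a tetrazolyl sulfone built from dihydro‑β‑ionone (NaBH4; Mitsunobu with PT‑SH; Mo/H2O2 oxidation), accepting chromatographic removal of the Z isomer.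
3. **Step 8 (NHK with the 2‑bromoallyl ether).** The vinyl‑metal can lose the allylic OR to give an allene.
   Fallback: use a Morita–Baylis–Hillman reaction of aldehyde 8 with methyl acrylate/DABCO, then DIBAL reduction of the ester and PMB protection of the primary alcohol. This gives the same 2‑(PMBOCH2)allylic alcohol 11.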